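**Retrosynthetic overview**
1. Target ⇐ C18 alcohol + Meldrum's acid; the alcohol ⇐ selective reduction of the saturated C18 aldehyde of an oxolane dialdehyde.
2. Ring B (oxolane, formed last) ⇐ 5-exo oxa-Michael addition of the C15 hydroxyl to C3 of the C18 enal in a 14-membered hydroxy dialdehyde, as in the presumed biosynthesis (sets C3 and C4).
3. Ring A (14-membered carbocycle, formed first) ⇐ tail-to-head cation–olefin closure of the C1–C2 bond in an acyclic geranylgeranyl-type bis(allylic chloride), made enantioselective by chiral anion-binding catalysis (sets C1); chloride ends on C15.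
4. Acyclic C20 chain ⇐ B-alkyl Suzuki union of a nerol-derived diene acetal with (Z)-2-iodobut-2-ene-1,4-diol; diene ⇐ Wittig reaction of a ketoacetal made from neryl bromide and 1,1-dimethoxyacetone.

Locants: cembrane numbering is used in the text. C1 carries the C15 isopropyl unit, C2 is the oxolane CH2, C3 the O-bearing CH, C4 carries C18, C8 carries C19 (CHO), C12 carries C20 (CH3).

Assumption: the (4R) centre of the target is the thermodynamically preferred C4 epimer of aldehyde 19 (C4 is epimerisable there). The catalyst antipode that gives (1R)-16 is used in step 7.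

**Step 1**
Reactants: 1 nerol, (2Z)-3,7-dimethylocta-2,6-dien-1-ol
Product: 2 neryl bromide, (2Z)-1-bromo-3,7-dimethylocta-2,6-diene
Conditions: PBr3 (0.4 equiv), pyridine (cat.), Et2O, −10 °C; used crude
Reagents that add atoms: phosphorus tribromide, BrP(Br)Br
Why: SN2 bromination of a primary allylic alcohol with PBr3 at low temperature goes without allylic transposition, so the (Z)-trisubstituted alkene of nerol is carried over unchanged.

**Step 2**
Reactants: 2 neryl bromide; 3 1,1-dimethoxypropan-2-one
Product: 5 (5Z)-1,1-dimethoxy-6,10-dimethylundeca-5,9-dien-2-one, via lithium enolate 4 (not isolated)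
Conditions: LiN(iPr)2 (2.0 equiv), 3 (2.0 equiv), THF, −78 °C; then 2, DMPU, −78 → 0 °C
Reagents that add atoms: none
Why: Kinetic deprotonation of the methyl ketone gives the less substituted enolate, and its SN2 C-alkylation by the primary allylic bromide (ketone enolate alkylation) keeps the (Z)-alkene.

**Step 3**
Reactants: 5 ketoacetal; 6 allyltriphenylphosphonium bromide
Product: 8 (3Z,7Z)-4-(dimethoxymethyl)-8,12-dimethyltrideca-1,3,7,11-tetraene, via allyl ylide 7 (not isolated)
Conditions: n-BuLi, THF, −78 → 0 °C; then 5, −78 °C → rt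
Reagents that add atoms: none
Why: Wittig olefination of the activated α,α-dialkoxy ketone with the semi-stabilised allyl ylide gives the 1,3-diene; the new C3=C4 alkene is expected as a Z/E mixture (Z drawn), which does not matter because this geometry is equilibrated at the enal stage in step 5.

**Step 4**
Reactants: 9 but-2-yne-1,4-diol
Product: 11 (2Z)-2-iodobut-2-ene-1,4-diol, via alkenylaluminate 10 (not isolated)
Conditions: NaAlH2(OCH2CH2OCH3)2 (2.2 equiv), THF, 0 °C → rt; then I2, −78 → 0 °C
Reagents that add atoms: iodine, [I][I]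
Why: Hydroxyl-directed trans-hydroalumination of the propargylic diol gives a cyclic alkenylaluminate that is iodinated with retention (hydroalumination–iodination), fixing the Z geometry.

**Step 5**
Reactants: 8 tetraene acetal; 11 (2Z)-2-iodobut-2-ene-1,4-diol
Product: 14 (2E,6E)-2-[(3Z)-4,8-dimethylnona-3,7-dien-1-yl]-8-hydroxy-6-(hydroxymethyl)octa-2,6-dienal, via alkylborane 12 (not isolated), via acetal diol 13 (not isolated)
Conditions: 9-BBN-H (1.1 equiv), THF, 0 °C → rt; then 11, PdCl2(dppf) (5 mol%; dppf = 1,1'-bis(diphenylphosphino)ferrocene), Cs2CO3, DMF/H2O, 50 °C; then aq. HCl (1 mol/L), THF, rt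
Reagents that add atoms: water, O
Why: 9-BBN hydroborates only the monosubstituted end of the diene (anti-Markovnikov), the B-alkyl Suzuki–Miyaura coupling proceeds with retention of the alkenyl iodide geometry, and aqueous HCl hydrolyses the unsaturated acetal and equilibrates the α-substituted enal to the more stable (E)-isomer by reversible conjugate addition.

**Step 6**
Reactants: 14 enal diol
Product: 15 (2E,6E)-8-chloro-6-(chloromethyl)-2-[(3Z)-4,8-dimethylnona-3,7-dien-1-yl]octa-2,6-dienal
Conditions: N-chlorosuccinimide (2.4 equiv), Me2S (2.6 equiv), CH2Cl2, −20 → 0 °C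
Reagents that add atoms: N-chlorosuccinimide, O=C1CCC(=O)N1Cl
Why: Corey–Kim chlorination converts both primary allylic alcohols into chlorides by SN2 displacement of an alkoxysulfonium ion, without allylic transposition and without touching the enal or the trisubstituted alkenes.

**Step 7 (key step, ring A)**
Reactants: 15 bis(allylic chloride)
Product: 16 (1E,5E,8R,11Z)-5-(chloromethyl)-8-(2-chloropropan-2-yl)-11-methylcyclotetradeca-1,5,11-triene-1-carbaldehyde [(1R)-15,18-dichlorocembra-3,7,11-trien-19-al]
Conditions: 1-[3,5-bis(trifluoromethyl)phenyl]-3-[3,3-dimethyl-1-oxo-1-[2-(phenanthren-9-yl)pyrrolidin-1-yl]butan-2-yl]urea (20 mol%; the unlike diastereomer, as the enantiomer giving (1R)-16), 4 Å molecular sieves, toluene (0.002 mol/L), −20 → 4 °C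
Reagents that add atoms: none
Why: Proposed new method: two urea molecules abstract chloride from C2 of 15 to give a tight chiral ion pair of the allyl cation with urea-bound chloride, ionisation being selective for this chloride because only it gives an allyl cation with a tertiary terminus (C4); the C7=C8 alkene is switched off by its formyl group, so the terminal prenyl alkene attacks C2 through C1 (Markovnikov, 14-membered ring), the catalyst arene shields one face of that alkene so that C1 forms as R, and collapse of the C15 cation with the bound chloride (net isomerisation) releases the catalyst; the closest known reaction types are the chiral-urea-catalysed enantioselective tail-to-head cyclisation of neryl chlorides and the SnCl4-induced 14-membered closure of geranylgeranoyl chloride onto its terminal alkene with chloride capture at C15.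

**Step 8**
Reactants: 16 macrocyclic dichloride
Product: 17 (1E,5E,8R,11Z)-8-(2-chloropropan-2-yl)-11-methylcyclotetradeca-1,5,11-triene-1,5-dicarbaldehyde
Conditions: N-methylmorpholine N-oxide (5 equiv), 4 Å molecular sieves, MeCN, 40 °C
Reagents that add atoms: N-methylmorpholine N-oxide, C[N+]1([O-])CCOCC1
Why: Ganem-type N-oxide oxidation: SN2 displacement of the primary allylic chloride by the N-oxide oxygen followed by base-induced N–O fragmentation gives the (E)-enal, while the tertiary chloride cannot react by SN2.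

**Step 9 (ring B)**
Reactants: 17 chloro dialdehyde
Product: 19 (1R,4Z,8E,12S,13R)-4,15,15-trimethyl-14-oxabicyclo[11.2.1]hexadeca-4,8-diene-8,12-dicarbaldehyde, via hydroxy dialdehyde 18 (not isolated)
Conditions: NaHCO3, acetone/H2O (2:1), 45 °C; then 1,8-diazabicyclo[5.4.0]undec-7-ene (0.3 equiv), CH2Cl2, 0 °C → rt
Reagents that add atoms: water, O
Why: SN1 hydrolysis of the tertiary chloride gives the C15 alcohol, which adds by a base-catalysed, reversible 5-exo-trig oxa-Michael reaction to C3 of the C18 enal (the presumed biosynthetic closure); the cis-bridged oxolane fixes C3 relative to C1, and C4, α to the new aldehyde, equilibrates to the thermodynamic epimer (same spatial arrangement as 4R in the target; the descriptor reads S here only because CHO outranks C3).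

**Step 10**
Reactants: 19 oxolane dialdehyde
Product: 20 (1R,4Z,8E,12R,13R)-12-(hydroxymethyl)-4,15,15-trimethyl-14-oxabicyclo[11.2.1]hexadeca-4,8-diene-8-carbaldehyde
Conditions: NaBH4 (0.5 equiv), EtOH/CH2Cl2 (3:7), −78 °C
Reagents that add atoms: none
Why: Chemoselective borohydride reduction: at −78 °C the saturated aldehyde is reduced much faster than the conjugated α-substituted enal, and no stereocentre is touched.

**Step 11**
Reactants: 20 hydroxy enal; 21 Meldrum's acid (2,2-dimethyl-1,3-dioxane-4,6-dione)
Product: 22 CNP0170412.1, 3-{[(1R,4Z,8E,12R,13R)-8-formyl-4,15,15-trimethyl-14-oxabicyclo[11.2.1]hexadeca-4,8-dien-12-yl]methoxy}-3-oxopropanoic acid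
Conditions: 21 (1.2 equiv), toluene, 90 °C
Reagents that add atoms: none
Why: Thermal acylation: the primary alcohol opens Meldrum's acid at a carbonyl group and the adduct loses acetone to give the malonic half ester directly, without base, so the enal and the stereocentres are untouched.

**Compound list**
1 | nerol, (2Z)-3,7-dimethylocta-2,6-dien-1-ol | CC(C)=CCC/C(C)=C\CO | starting material
2 | neryl bromide, (2Z)-1-bromo-3,7-dimethylocta-2,6-diene | CC(C)=CCC/C(C)=C\CBr | intermediate
3 | 1,1-dimethoxypropan-2-one | CC(=O)C(OC)OC | starting material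
4 | lithium 3,3-dimethoxyprop-1-en-2-olate (lithium enolate of 3) | [Li+].[O-]C(=C)C(OC)OC | intermediate
5 | (5Z)-1,1-dimethoxy-6,10-dimethylundeca-5,9-dien-2-one | CC(C)=CCC/C(C)=C\CCC(=O)C(OC)OC | intermediate
6 | allyltriphenylphosphonium bromide | C=CC[P+](c1ccccc1)(c1ccccc1)c1ccccc1.[Br-] | starting material
7 | allylidene(triphenyl)phosphorane | C=CC=P(c1ccccc1)(c1ccccc1)c1ccccc1 | intermediate
8 | (3Z,7Z)-4-(dimethoxymethyl)-8,12-dimethyltrideca-1,3,7,11-tetraene (3E isomer accompanies it and is carried on) | C=C/C=C(\C(OC)OC)CC/C=C(/C)CCC=C(C)C | intermediate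
9 | but-2-yne-1,4-diol | OCC#CCO | starting material
10 | cyclic (Z)-alkenylaluminate of 9 (idealised as the disodium salt) | [Na+].[Na+].[O-]C/C(=C/CO1)[Al-]1(OCCOC)OCCOC | intermediate
11 | (2Z)-2-iodobut-2-ene-1,4-diol | OC/C=C(\I)CO | intermediate
12 | 9-[(3Z,7Z)-4-(dimethoxymethyl)-8,12-dimethyltrideca-3,7,11-trien-1-yl]-9-borabicyclo[3.3.1]nonane | B1(CC/C=C(\C(OC)OC)CC/C=C(/C)CCC=C(C)C)C2CCCC1CCC2 | intermediate
13 | (2E,6Z,10Z)-7-(dimethoxymethyl)-3-(hydroxymethyl)-11,15-dimethylhexadeca-2,6,10,14-tetraen-1-ol | OC/C=C(/CO)CC/C=C(\C(OC)OC)CC/C=C(/C)CCC=C(C)C | intermediate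
14 | (2E,6E)-2-[(3Z)-4,8-dimethylnona-3,7-dien-1-yl]-8-hydroxy-6-(hydroxymethyl)octa-2,6-dienal | OC/C=C(/CO)CC/C=C(/C=O)CC/C=C(/C)CCC=C(C)C | intermediate
15 | (2E,6E)-8-chloro-6-(chloromethyl)-2-[(3Z)-4,8-dimethylnona-3,7-dien-1-yl]octa-2,6-dienal | ClC/C=C(/CCl)CC/C=C(/C=O)CC/C=C(/C)CCC=C(C)C | intermediate
16 | (1E,5E,8R,11Z)-5-(chloromethyl)-8-(2-chloropropan-2-yl)-11-methylcyclotetradeca-1,5,11-triene-1-carbaldehyde | ClC(C)(C)[C@H]1C/C=C(/CCl)CC/C=C(/C=O)CC/C=C(/C)CC1 | intermediate
17 | (1E,5E,8R,11Z)-8-(2-chloropropan-2-yl)-11-methylcyclotetradeca-1,5,11-triene-1,5-dicarbaldehyde | ClC(C)(C)[C@H]1C/C=C(/C=O)CC/C=C(/C=O)CC/C=C(/C)CC1 | intermediate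
18 | (1E,5E,8R,11Z)-8-(2-hydroxypropan-2-yl)-11-methylcyclotetradeca-1,5,11-triene-1,5-dicarbaldehyde | OC(C)(C)[C@H]1C/C=C(/C=O)CC/C=C(/C=O)CC/C=C(/C)CC1 | intermediate
19 | (1R,4Z,8E,12S,13R)-4,15,15-trimethyl-14-oxabicyclo[11.2.1]hexadeca-4,8-diene-8,12-dicarbaldehyde | C/C1=C/CC/C(C=O)=C\CC[C@H](C=O)[C@H]2C[C@@H](CC1)C(C)(C)O2 | intermediate
20 | (1R,4Z,8E,12R,13R)-12-(hydroxymethyl)-4,15,15-trimethyl-14-oxabicyclo[11.2.1]hexadeca-4,8-diene-8-carbaldehyde | C/C1=C/CC/C(C=O)=C\CC[C@H](CO)[C@H]2C[C@@H](CC1)C(C)(C)O2 | intermediate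
21 | Meldrum's acid, 2,2-dimethyl-1,3-dioxane-4,6-dione | CC1(C)OC(=O)CC(=O)O1 | starting material
22 | CNP0170412.1, 3-{[(1R,4Z,8E,12R,13R)-8-formyl-4,15,15-trimethyl-14-oxabicyclo[11.2.1]hexadeca-4,8-dien-12-yl]methoxy}-3-oxopropanoic acid | C/C1=C/CC/C(C=O)=C\CC[C@H](COC(=O)CC(=O)O)[C@H]2C[C@@H](CC1)C(C)(C)O2 | target

**Step count**
Total: 11 steps (step 4 is a one-step side branch). Longest linear sequence: 10 steps from nerol (steps 1, 2, 3, 5, 6, 7, 8, 9, 10, 11).

**Three steps most likely to fail**

Step 7 (macrocyclisation). The urea may not ionise the inductively deactivated allylic chloride, closure through C11 to a 10-membered ring or E1 loss from the C15 cation may compete, and the level of asymmetric induction for a 14-membered closure is unknown. Fallback: give up catalyst control of C1. From 15, SnCl4 (1.1 equiv) in CH2Cl2 at −78 °C and 0.002 mol/L (the stoichiometric Lewis-acid ionisation known to close the 14-membered ring of geranylgeranoyl chloride) gives the racemic macrocyclic dichloride F1. The N-oxide oxidation of step 8 turns it into the racemic chloro dialdehyde F2, and the bicarbonate hydrolysis of step 9 gives the racemic hydroxy dialdehyde F3. The oxolane closure is then run as a kinetic resolution with 9-amino-9-deoxy-epi-quinine or -epi-quinidine bis(trifluoroacetate) (20 mol%, pseudoenantiomer chosen for the C3 configuration of 19; toluene, 0 °C). Iminium activation of the α-substituted C18 enal lets the catalyst dictate the new C3 centre, and only the (1R)-enantiomer can reach the cis-bridged oxolane with that C3 configuration. It alone is converted (C4 is then equilibrated with the amidine base as in step 9), and the route is rejoined at 19. The unreacted (8S)-hydroxy dialdehyde F4 is removed by chromatography.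

Step 9 (oxa-Michael closure). The tertiary alcohol may add sluggishly, the adduct may revert, or the C4 equilibrium may favour the wrong epimer.

Step 11 (malonylation). Meldrum's acid or the product half ester may condense with the free enal (Knoevenagel) at 90 °C. Fallback: acylate cold and unmask afterwards. From 20, 3-(allyloxy)-3-oxopropanoic acid, dicyclohexylcarbodiimide and 4-(dimethylamino)pyridine (cat.) in CH2Cl2 at 0 °C give the allyl malonate F5. Pd(PPh3)4 (zerovalent palladium, 5 mol%) with morpholine in THF at rt removes the allyl group and gives 22.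

**Further compounds**
F1 | step 7 | racemic 16, (1E,5E,11Z)-5-(chloromethyl)-8-(2-chloropropan-2-yl)-11-methylcyclotetradeca-1,5,11-triene-1-carbaldehyde | ClC(C)(C)C1C/C=C(/CCl)CC/C=C(/C=O)CC/C=C(/C)CC1
F2 | step 7 | racemic 17, (1E,5E,11Z)-8-(2-chloropropan-2-yl)-11-methylcyclotetradeca-1,5,11-triene-1,5-dicarbaldehyde | ClC(C)(C)C1C/C=C(/C=O)CC/C=C(/C=O)CC/C=C(/C)CC1
F3 | step 7 | racemic 18, (1E,5E,11Z)-8-(2-hydroxypropan-2-yl)-11-methylcyclotetradeca-1,5,11-triene-1,5-dicarbaldehyde | OC(C)(C)C1C/C=C(/C=O)CC/C=C(/C=O)CC/C=C(/C)CC1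
F4 | step 7 | (1E,5E,8S,11Z)-8-(2-hydroxypropan-2-yl)-11-methylcyclotetradeca-1,5,11-triene-1,5-dicarbaldehyde (enantiomer of 18) | OC(C)(C)[C@@H]1C/C=C(/C=O)CC/C=C(/C=O)CC/C=C(/C)CC1
F5 | step 11 | prop-2-en-1-yl [(1R,4Z,8E,12R,13R)-8-formyl-4,15,15-trimethyl-14-oxabicyclo[11.2.1]hexadeca-4,8-dien-12-yl]methyl propanedioate | C/C1=C/CC/C(C=O)=C\CC[C@H](COC(=O)CC(=O)OCC=C)[C@H]2C[C@@H](CC1)C(C)(C)O2
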